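**Retrosynthetic overview**
1. Target ⇒ C2-symmetric 4,4'-diol 19 by oxidising one of its two equivalent hydroxyls (last step); 19 ⇒ 2 × C15 phosphonium salt 14 + C10 dialdehyde 15 by double Wittig at C11=C12 and C11'=C12'.
2. 14 ⇒ C13 enone 10 (vinyl Grignard, PPh3·HBr). The 4-OH comes from an isopropenyl group by Criegee rearrangement with retention, so C4 is the stereocentre bought in (S)-carvone.
3. Key disconnection C6–C7: photochemical deoxygenative radical alkenylation of alcohol 6 with but-3-yn-2-one, then equilibration of C6 to the all-equatorial isomer under control of C4/C5.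
4. 6 ⇒ (S)-carvone: reductive methylation (C1 gem-dimethyl), enolate methylation trans to the C4 substituent (C5), ketone reduction.
5. Ring order: no ring is built; each cyclohexane is the intact carvone ring, and the polyene is assembled last.

Assumption: positions in the text use carotenoid numbering (ring C1–C6, chain C7–C15, primes for the keto half), IUPAC locants appear only inside compound names, and the reagents named in the steps are bought.

**Step 1**
Reactants: 1 (S)-(+)-carvone
Product: 3 (5S)-2,2-dimethyl-5-(prop-1-en-2-yl)cyclohexan-1-one, via lithium enolate 2 (not isolated)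
Conditions: LiBH(s-Bu)3, THF, −78 °C; then MeI, −78 → 25 °C
Reagents that add atoms: iodomethane, CI
Why: Conjugate hydride reduction gives only the C1–C2 enolate, and its C-methylation (reductive alkylation of an enone) builds the quaternary carbon that becomes C1 of the end group; the bought stereocentre is untouched.

**Step 2**
Reactants: 3 (5S)-2,2-dimethyl-5-(prop-1-en-2-yl)cyclohexan-1-one
Product: 5 (5S,6R)-2,2,6-trimethyl-5-(prop-1-en-2-yl)cyclohexan-1-one, via lithium enolate 4 (not isolated)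
Conditions: LiN(i-Pr)2, THF, −78 °C; MeI, −78 → 0 °C; then NaOMe (cat.), MeOH, 25 °C
Reagents that add atoms: iodomethane, CI
Why: Enolate alkylation: only one α-carbon can be deprotonated, MeI enters anti to the neighbouring isopropenyl group, and alkoxide equilibration secures the diequatorial trans isomer (an axial methyl would clash with the axial 2-methyl), so the future C5 is set by the bought centre.

**Step 3**
Reactants: 5 (5S,6R)-2,2,6-trimethyl-5-(prop-1-en-2-yl)cyclohexan-1-one
Product: 6 (1RS,5S,6R)-2,2,6-trimethyl-5-(prop-1-en-2-yl)cyclohexan-1-ol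
Conditions: LiAlH4, Et2O, 0 → 25 °C
Reagents that add atoms: none
Why: Hydride reduction of the hindered ketone; the carbinol configuration does not matter because this carbon becomes a planar radical in step 4.

**Step 4**
Reactants: 6 (1RS,5S,6R)-2,2,6-trimethyl-5-(prop-1-en-2-yl)cyclohexan-1-ol; 7 but-3-yn-2-one
Product: 10 (3E)-4-[(1S,5S,6R)-2,2,6-trimethyl-5-(prop-1-en-2-yl)cyclohexyl]but-3-en-2-one, via benzoxazoline acetal 8 (not isolated), via 1R epimer 9 (not isolated)
Conditions: 5,7-di-tert-butyl-3-phenyl-1,3-benzoxazol-3-ium tetrafluoroborate (1.2 equiv), pyridine, MTBE, 25 °C; then 7 (1.5 equiv), [Ir(ppy)2(dtbbpy)]PF6 (1 mol%), quinuclidine (0.5 equiv), MTBE/DMSO, 450 nm LEDs, 25 °C; evaporate, then KOt-Bu (0.2 equiv), t-BuOH/THF, 25 °C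
Reagents that add atoms: none
Why: Proposed new method: the alcohol is condensed to N,O-acetal 8, the excited iridium photocatalyst oxidises it, and loss of the acetal proton followed by β-scission expels the secondary ring radical, which adds Giese-fashion to the terminal carbon of the ynone to form the C6–C7 bond; reduction and protonation of the vinyl radical give the enone, and because C6–H is γ to the carbonyl, catalytic alkoxide equilibrates the alkene geometry and C6 through the dienolate to the all-equatorial E isomer, so C6 is dictated by the carvone-derived C4/C5 centres; the closest known chemistry is the photoredox deoxygenative Giese alkylation of benzoxazolium-activated alcohols and radical hydroalkylation of ynones, not yet shown for a 2,2,6-trisubstituted cyclohexanol or with an alkyne acceptor.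

**Step 5**
Reactants: 10 (3E)-4-[(1S,5S,6R)-2,2,6-trimethyl-5-(prop-1-en-2-yl)cyclohexyl]but-3-en-2-one
Product: 12 (1S,2S,3S)-2,4,4-trimethyl-3-[(1E)-3-oxobut-1-en-1-yl]cyclohexyl acetate, via methoxy hydroperoxide 11 (not isolated)
Conditions: O3 (1.0 equiv, Sudan Red end point), CH2Cl2/MeOH 5:1, −78 °C; then Ac2O, Et3N, DMAP (cat.), CH2Cl2, 0 → 25 °C
Reagents that add atoms: ozone, [O-][O+]=O; methanol, CO
Why: Criegee rearrangement of the acetylated methoxy hydroperoxide: the ring carbon migrates from carbon to oxygen with retention, so the bought stereocentre becomes the C4–O centre (4S); ozone attacks the electron-rich isopropenyl group far faster than the enone.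

**Step 6**
Reactants: 12 (1S,2S,3S)-2,4,4-trimethyl-3-[(1E)-3-oxobut-1-en-1-yl]cyclohexyl acetate
Product: 13 (1S,2S,3S)-3-[(1E)-3-hydroxy-3-methylpenta-1,4-dien-1-yl]-2,4,4-trimethylcyclohexan-1-ol
Conditions: CH2=CHMgBr (3.5 equiv), THF, −20 → 0 °C
Reagents that add atoms: vinylmagnesium bromide, C=C[Mg]Br
Why: Grignard 1,2-addition to the methyl ketone (the vinyl-ionol reaction); excess reagent also cleaves the acetate, no ring stereocentre is involved, and the new carbinol centre is erased in step 7.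

**Step 7**
Reactants: 13 (1S,2S,3S)-3-[(1E)-3-hydroxy-3-methylpenta-1,4-dien-1-yl]-2,4,4-trimethylcyclohexan-1-ol
Product: 14 {(2E,4E)-5-[(1S,5S,6S)-5-hydroxy-2,2,6-trimethylcyclohexyl]-3-methylpenta-2,4-dien-1-yl}triphenylphosphonium bromide
Conditions: PPh3·HBr, MeOH, 25 °C; crystallisation from EtOAc
Reagents that add atoms: triphenylphosphine hydrobromide, [Br-].[PH+](c1ccccc1)(c1ccccc1)c1ccccc1
Why: SN1-type allylic transposition: HBr ionises the tertiary bis-allylic alcohol to a pentadienyl cation that PPh3 captures at the unhindered terminus to give the thermodynamic 2E,4E Wittig salt; the secondary hydroxyl and C6 are unaffected, as in the α-ionone series.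

**Step 8**
Reactants: 14 {(2E,4E)-5-[(1S,5S,6S)-5-hydroxy-2,2,6-trimethylcyclohexyl]-3-methylpenta-2,4-dien-1-yl}triphenylphosphonium bromide; 15 (2E,4E,6E)-2,7-dimethylocta-2,4,6-trienedial
Product: 19 (all-E)-(4S,5S,6S,4'S,5'S,6'S)-5,6,5',6'-tetrahydro-β,β-carotene-4,4'-diol, via ylide 16 (not isolated), via hydroxy aldehyde 17 (not isolated), via 11Z isomer 18 (not isolated)
Conditions: 14 (2.2 equiv), 15 (1.0 equiv), NaOMe (2.3 equiv), CH2Cl2/MeOH, 0 → 25 °C; then heptane, 90 °C, N2, dark
Reagents that add atoms: none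
Why: Double Wittig olefination of the symmetrical dialdehyde with two equivalents of the ylide made in situ forms both C11=C12 bonds in one operation (the free hydroxyls need no protection), thermal equilibration converts the 11Z isomers into the all-E polyene, and no stereocentre is touched.

**Step 9**
Reactants: 19 (all-E)-(4S,5S,6S,4'S,5'S,6'S)-5,6,5',6'-tetrahydro-β,β-carotene-4,4'-diol
Product: 20 (all-E)-(4S,5S,6S,5'S,6'S)-4-hydroxy-5,6,5',6'-tetrahydro-β,β-caroten-4'-one
Conditions: Dess–Martin periodinane (1.0 equiv, added over 1 h), NaHCO3, CH2Cl2, 0 °C, dark; chromatography, recovered 19 resubmitted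
Reagents that add atoms: none
Why: Dess–Martin oxidation under buffered, non-enolising conditions; the two hydroxyls are equivalent and remote, so one equivalent of oxidant gives the mono-ketone statistically (close to half of the material per pass, with the diol recovered and recycled), and the neighbouring centre C5' is not touched and is in any case the more stable equatorial epimer.

**Compound list**
1 | (S)-(+)-carvone, (5S)-2-methyl-5-(prop-1-en-2-yl)cyclohex-2-en-1-one | O=C1C[C@@H](C(C)=C)CC=C1C | starting material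
2 | lithium (5S)-2-methyl-5-(prop-1-en-2-yl)cyclohex-1-en-1-olate | [Li+].[O-]C1=C(C)CC[C@H](C(C)=C)C1 | intermediate
3 | (5S)-2,2-dimethyl-5-(prop-1-en-2-yl)cyclohexan-1-one | O=C1C[C@@H](C(C)=C)CCC1(C)C | intermediate
4 | lithium (3S)-6,6-dimethyl-3-(prop-1-en-2-yl)cyclohex-1-en-1-olate | [Li+].[O-]C1=C[C@@H](C(C)=C)CCC1(C)C | intermediate
5 | (5S,6R)-2,2,6-trimethyl-5-(prop-1-en-2-yl)cyclohexan-1-one | O=C1[C@H](C)[C@@H](C(C)=C)CCC1(C)C | intermediate
6 | (1RS,5S,6R)-2,2,6-trimethyl-5-(prop-1-en-2-yl)cyclohexan-1-ol (both C1 epimers) | OC1[C@H](C)[C@@H](C(C)=C)CCC1(C)C | intermediate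
7 | but-3-yn-2-one | CC(=O)C#C | starting material
8 | 5,7-di-tert-butyl-3-phenyl-2-{[(5S,6R)-2,2,6-trimethyl-5-(prop-1-en-2-yl)cyclohexyl]oxy}-2,3-dihydro-1,3-benzoxazole (epimers at the carbinol and acetal carbons) | O(C1[C@H](C)[C@@H](C(C)=C)CCC1(C)C)C1Oc2c(C(C)(C)C)cc(C(C)(C)C)cc2N1c1ccccc1 | intermediate
9 | (3E)-4-[(1R,5S,6R)-2,2,6-trimethyl-5-(prop-1-en-2-yl)cyclohexyl]but-3-en-2-one (kinetic axial epimer, formed together with 3Z isomers) | CC(=O)/C=C/[C@@H]1[C@H](C)[C@@H](C(C)=C)CCC1(C)C | intermediate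
10 | (3E)-4-[(1S,5S,6R)-2,2,6-trimethyl-5-(prop-1-en-2-yl)cyclohexyl]but-3-en-2-one | CC(=O)/C=C/[C@H]1[C@H](C)[C@@H](C(C)=C)CCC1(C)C | intermediate
11 | (3E)-4-[(1S,5S,6S)-5-(1-hydroperoxy-1-methoxyethyl)-2,2,6-trimethylcyclohexyl]but-3-en-2-one (both epimers at the peroxy carbon) | CC(=O)/C=C/[C@H]1[C@H](C)[C@@H](C(C)(OC)OO)CCC1(C)C | intermediate
12 | (1S,2S,3S)-2,4,4-trimethyl-3-[(1E)-3-oxobut-1-en-1-yl]cyclohexyl acetate | CC(=O)/C=C/[C@H]1[C@H](C)[C@@H](OC(C)=O)CCC1(C)C | intermediate
13 | (1S,2S,3S)-3-[(1E)-3-hydroxy-3-methylpenta-1,4-dien-1-yl]-2,4,4-trimethylcyclohexan-1-ol (both epimers at the tertiary carbinol) | C=CC(C)(O)/C=C/[C@H]1[C@H](C)[C@@H](O)CCC1(C)C | intermediate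
14 | {(2E,4E)-5-[(1S,5S,6S)-5-hydroxy-2,2,6-trimethylcyclohexyl]-3-methylpenta-2,4-dien-1-yl}triphenylphosphonium bromide | [Br-].C(/C=C(C)/C=C/[C@H]1[C@H](C)[C@@H](O)CCC1(C)C)[P+](c1ccccc1)(c1ccccc1)c1ccccc1 | intermediate
15 | (2E,4E,6E)-2,7-dimethylocta-2,4,6-trienedial | O=C/C(C)=C/C=C/C=C(C)/C=O | starting material
16 | [(2E,4E)-5-[(1S,5S,6S)-5-hydroxy-2,2,6-trimethylcyclohexyl]-3-methylpenta-2,4-dien-1-ylidene](triphenyl)-λ5-phosphane (ylide of 14) | [CH-]([P+](c1ccccc1)(c1ccccc1)c1ccccc1)/C=C(C)/C=C/[C@H]1[C@H](C)[C@@H](O)CCC1(C)C | intermediate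
17 | (2E,4E,6E,8E,10E,12E)-13-[(1S,5S,6S)-5-hydroxy-2,2,6-trimethylcyclohexyl]-2,7,11-trimethyltrideca-2,4,6,8,10,12-hexaenal (product of the first condensation, formed together with its 8Z isomer) | CC(/C=C/C=C(C)/C=C/[C@H]1[C@H](C)[C@@H](O)CCC1(C)C)=C\C=C\C=C(C)\C=O | intermediate
18 | (11Z)-(4S,5S,6S,4'S,5'S,6'S)-5,6,5',6'-tetrahydro-β,β-carotene-4,4'-diol (stands for the 11Z and 11Z,11'Z isomers formed beside the all-E diol) | CC(/C=C\C=C(C)\C=C\[C@H]1[C@H](C)[C@@H](O)CCC1(C)C)=C\C=C\C=C(C)\C=C\C=C(C)\C=C\[C@H]1[C@H](C)[C@@H](O)CCC1(C)C | intermediate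
19 | (all-E)-(4S,5S,6S,4'S,5'S,6'S)-5,6,5',6'-tetrahydro-β,β-carotene-4,4'-diol | CC(/C=C/C=C(C)/C=C/[C@H]1[C@H](C)[C@@H](O)CCC1(C)C)=C\C=C\C=C(C)\C=C\C=C(C)\C=C\[C@H]1[C@H](C)[C@@H](O)CCC1(C)C | intermediate
20 | (all-E)-(4S,5S,6S,5'S,6'S)-4-hydroxy-5,6,5',6'-tetrahydro-β,β-caroten-4'-one (CNP0107241.1) | CC(/C=C/C=C(C)/C=C/[C@H]1[C@H](C)[C@@H](O)CCC1(C)C)=C\C=C\C=C(C)\C=C\C=C(C)\C=C\[C@H]1[C@H](C)C(=O)CCC1(C)C | target

**Step count and risks**
Total step count: 9. Longest linear sequence: 9 steps (1 → 3 → 5 → 6 → 10 → 12 → 13 → 14 → 19 → 20); two equivalents of salt 14 enter step 8.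

Steps most likely to fail:

Step 4 (the new photochemical C6–C7 coupling). The 2,2,6-trisubstituted cyclohexanol may condense slowly with the benzoxazolium salt, and the hindered radical may be reduced before it adds. The equilibrium at C6 is expected to be only about 5:1 or somewhat better, so the minor epimer would be resubmitted to the base. The fallback uses known chemistry, sets out from ketone 5 and returns at enone 10. Corey–Chaykovsky methylenation (Me3S+ I−, n-BuLi, THF) gives the spiro-epoxide (7S,8R)-4,4,8-trimethyl-7-(prop-1-en-2-yl)-1-oxaspiro[2.5]octane F1. MgBr2·OEt2 rearranges it (Meinwald), and K2CO3/MeOH equilibration of the α-carbon delivers the all-equatorial (1S,5S,6R)-2,2,6-trimethyl-5-(prop-1-en-2-yl)cyclohexane-1-carbaldehyde F2. Wittig reaction with Ph3P=CHC(O)CH3 in toluene at 90 °C then gives 10.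

Step 5 (selective ozonolysis beside the enone, then Criegee rearrangement). Over-ozonolysis of the enone or an incomplete rearrangement would cost material. The fallback sets out from 10 and returns at 12. Ozonolysis with Me2S work-up gives (3E)-4-[(1S,5S,6S)-5-acetyl-2,2,6-trimethylcyclohexyl]but-3-en-2-one F3, kept free of base. Baeyer–Villiger oxidation (m-CPBA, NaHCO3, CH2Cl2) of the saturated methyl ketone, with the secondary ring carbon migrating with retention and the conjugated ketone left alone, gives 12.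

Step 9 (oxidation of one of two equivalent hydroxyls). The selectivity is statistical, so at best about half of the diol is converted per pass, and the mono-ketone must be separated from the diol and the diketone on a sensitive polyene. The fallback sets out from phosphonium salt 14 and returns at target 20; it makes the ketone before the second ring is attached, so nothing has to be differentiated.
- Slow addition of 14 to dialdehyde 15 (3 equiv) with NaOMe in CH2Cl2/MeOH gives hydroxy aldehyde 17, here isolated, together with (2E,4E,6E,8Z,10E,12E)-13-[(1S,5S,6S)-5-hydroxy-2,2,6-trimethylcyclohexyl]-2,7,11-trimethyltrideca-2,4,6,8,10,12-hexaenal F4. I2 (1 mol%) in CH2Cl2 in daylight converts this isomer into 17.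
- Dess–Martin periodinane with NaHCO3 oxidises 17 to (2E,4E,6E,8E,10E,12E)-2,7,11-trimethyl-13-[(1S,6S)-2,2,6-trimethyl-5-oxocyclohexyl]trideca-2,4,6,8,10,12-hexaenal F5.
- Ylide 16, preformed from 14 with NaN(SiMe3)2 (1.0 equiv) in THF at −78 °C, is added to F5. The ylide is too weak a base to enolise the hindered ring ketone, and 5'S is the more stable epimer in any case.
- The crude product contains (11Z)-(4S,5S,6S,5'S,6'S)-4-hydroxy-5,6,5',6'-tetrahydro-β,β-caroten-4'-one F6, and heating in heptane at 80 °C in the dark gives 20.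

**Further compounds**
F1 | step 4 | (7S,8R)-4,4,8-trimethyl-7-(prop-1-en-2-yl)-1-oxaspiro[2.5]octane (both spiro epimers) | O1CC12[C@H](C)[C@@H](C(C)=C)CCC2(C)C
F2 | step 4 | (1S,5S,6R)-2,2,6-trimethyl-5-(prop-1-en-2-yl)cyclohexane-1-carbaldehyde | O=C[C@H]1[C@H](C)[C@@H](C(C)=C)CCC1(C)C
F3 | step 5 | (3E)-4-[(1S,5S,6S)-5-acetyl-2,2,6-trimethylcyclohexyl]but-3-en-2-one | CC(=O)/C=C/[C@H]1[C@H](C)[C@@H](C(C)=O)CCC1(C)C
F4 | step 9 | (2E,4E,6E,8Z,10E,12E)-13-[(1S,5S,6S)-5-hydroxy-2,2,6-trimethylcyclohexyl]-2,7,11-trimethyltrideca-2,4,6,8,10,12-hexaenal | CC(/C=C\C=C(C)\C=C\[C@H]1[C@H](C)[C@@H](O)CCC1(C)C)=C\C=C\C=C(C)\C=O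
F5 | step 9 | (2E,4E,6E,8E,10E,12E)-2,7,11-trimethyl-13-[(1S,6S)-2,2,6-trimethyl-5-oxocyclohexyl]trideca-2,4,6,8,10,12-hexaenal | CC(/C=C/C=C(C)/C=C/[C@H]1[C@H](C)C(=O)CCC1(C)C)=C\C=C\C=C(C)\C=O
F6 | step 9 | (11Z)-(4S,5S,6S,5'S,6'S)-4-hydroxy-5,6,5',6'-tetrahydro-β,β-caroten-4'-one | CC(/C=C\C=C(C)\C=C\[C@H]1[C@H](C)[C@@H](O)CCC1(C)C)=C\C=C\C=C(C)\C=C\C=C(C)\C=C\[C@H]1[C@H](C)C(=O)CCC1(C)C
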